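The route rests on cutting the bond between the lactam nitrogen and C20 of the 1,3,5-trisubstituted benzene ring (C16–C21). C16, C18 and C20 are mutually meta, so the arene maps onto 3,5-dibromophenol. Its two equivalent C–Br bonds serve in turn for the C15 carbinol and for nitrogen. A copper/diamine Goldberg amidation forms N–C20 and closes the 19-membered lactam in one operation, creating no stereocentre. Its precursor is the complete open chain: a C1 primary (E)-enamide at one end and the aryl bromide at the other. All seven stereocentres and both E-alkenes are in place, C11/C15 are TBS ethers, the phenol is a TIPS ether, and only the C7 hydroxyl is free.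

Key step: step 21

Remark on the chemistry: ansamycin numbering is used (C1 lactam carbonyl, C2–C15 ansa chain, C16 on C15, C18 bearing O, C20 bearing N). The target is read as 2E,8E,6S,7S,10S,11R,12S,14S,15R, that is 6,7-syn, 10,11-syn, 11,12-anti and 14,15-syn, so the propargylation must be a syn-selective, open-transition-state variant.
Abbreviations: Tr = triphenylmethyl; TBS = tert-butyldimethylsilyl; TIPS = triisopropylsilyl; RAMP = (R)-1-amino-2-(methoxymethyl)pyrrolidine; DMP = Dess–Martin periodinane; MIB = 3-exo-morpholinoisoborneol; TEEDA = N,N,N′,N′-tetraethylethylenediamine; DMEDA = N,N′-dimethylethylenediamine.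

**Common building block (used twice: C3–C7 and C11–C15)**

Step 1
Reactants: 1 (S)-glycidyl trityl ether
Product: 2 (2S)-1-(trityloxy)hex-5-en-2-ol
Conditions: allylMgCl, CuI (10 mol %), THF, −40 → 0 °C
Reagents that add atoms: allylmagnesium chloride, C=CC[Mg]Cl
Why: Copper-catalysed Grignard opening of a terminal epoxide (SN2 at the unsubstituted carbon) leaves the C–O stereocentre of the chiral-pool epoxide untouched, so it arrives as the S carbinol that later becomes both C6 and C12.

Step 2
Reactants: 2 (2S)-1-(trityloxy)hex-5-en-2-ol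
Product: 3 (5S)-5-methoxy-6-(trityloxy)hex-1-ene
Conditions: NaH, MeI, THF/DMF, 0 °C → rt
Reagents that add atoms: iodomethane, CI
Why: Williamson etherification of the only hydroxyl group is safe here because the trityl ether cannot migrate and the stereocentre is not involved.

**Fragment 1 (C1–C7 aldehyde)**

Step 3
Reactants: 3 (5S)-5-methoxy-6-(trityloxy)hex-1-ene; 4 methyl methacrylate
Product: 5 methyl (2E,6S)-6-methoxy-2-methyl-7-(trityloxy)hept-2-enoate
Conditions: 4 (10 equiv), second-generation Hoveyda–Grubbs catalyst (5 mol %), CH2Cl2, 40 °C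
Reagents that add atoms: none
Why: Olefin cross-metathesis between an unhindered terminal alkene and excess methacrylate, which does not homodimerise, is driven by loss of ethene and should give the thermodynamically preferred E-trisubstituted C2=C3 enoate.

Step 4
Reactants: 5 methyl (2E,6S)-6-methoxy-2-methyl-7-(trityloxy)hept-2-enoate
Product: 6 methyl (2E,6S)-7-hydroxy-6-methoxy-2-methylhept-2-enoate
Conditions: p-TsOH·H2O (10 mol %), MeOH/CH2Cl2, rt
Reagents that add atoms: none
Why: Acid-catalysed SN1 methanolysis of the trityl ether runs through the stabilised trityl cation under conditions that leave the methyl ether and the enoate alone.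

Step 5
Reactants: 6 methyl (2E,6S)-7-hydroxy-6-methoxy-2-methylhept-2-enoate
Product: 7 methyl (2E,6S)-6-methoxy-2-methyl-7-oxohept-2-enoate
Conditions: DMP, pyridine, CH2Cl2, 0 °C → rt; used directly
Reagents that add atoms: none
Why: Dess–Martin oxidation stops at the aldehyde under near-neutral conditions, so the enolisable α-methoxy centre C6 should not epimerise.

**Fragment 2 (C8–C10 allenylstannane)**

Step 6
Reactants: 8 but-3-yn-2-ol (the single enantiomer that furnishes the stannane required in step 17)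
Product: 10 pent-3-yn-2-ol, via dilithiated butynol 9 (not isolated)
Conditions: n-BuLi (2.1 equiv), THF, −78 → 0 °C; MeI (1.0 equiv), DMPU, −78 °C → rt
Reagents that add atoms: iodomethane, CI
Why: Alkylation of the alkoxide–acetylide dianion occurs at the more nucleophilic carbon terminus, so the future C8 methyl group is installed before any aryl bromide is present and the carbinol centre is untouched.

Step 7
Reactants: 10 pent-3-yn-2-ol
Product: 11 pent-3-yn-2-yl methanesulfonate
Conditions: MsCl, Et3N, CH2Cl2, −78 → 0 °C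
Reagents that add atoms: methanesulfonyl chloride, CS(=O)(=O)Cl
Why: Mesylate formation takes place at oxygen and does not touch the C–O stereocentre.

Step 8
Reactants: 11 pent-3-yn-2-yl methanesulfonate
Product: 12 tributyl(penta-2,3-dien-2-yl)stannane
Conditions: Bu3SnH, LDA, THF, 0 °C; CuBr·SMe2, −78 °C; then 11, −78 °C
Reagents that add atoms: tributyltin hydride, CCCC[SnH](CCCC)CCCC
Why: SN2′ displacement of a propargylic mesylate by a stannylcuprate is anti-selective, which transfers the central chirality of the mesylate into the axial chirality of the allenylstannane.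

**Main line**

Step 9
Reactants: 3 (5S)-5-methoxy-6-(trityloxy)hex-1-ene; 13 RAMP
Product: 15 (E)-RAMP hydrazone of (4S)-4-methoxy-5-(trityloxy)pentanal, via aldehyde 14 (not isolated)
Conditions: O3, CH2Cl2, −78 °C; PPh3, → rt; concentrate; 13, MgSO4, CH2Cl2, 0 °C → rt
Reagents that add atoms: none
Why: Ozonolysis cleaves the only alkene to the C15 aldehyde, evaporation removes formaldehyde, and condensation of the crude aldehyde with the hydrazine gives the E hydrazone needed for an Enders alkylation.

Step 10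
Reactants: 15 (E)-RAMP hydrazone of (4S)-4-methoxy-5-(trityloxy)pentanal
Product: 17 (E)-RAMP hydrazone of (2S,4S)-4-methoxy-2-methyl-5-(trityloxy)pentanal, via lithium azaenolate 16 (not isolated)
Conditions: LDA, THF, 0 °C; MeI, −100 °C → rt
Reagents that add atoms: iodomethane, CI
Why: In the Enders RAMP-hydrazone alkylation the chelated lithium azaenolate is methylated on the face left open by the methoxymethylpyrrolidine, which sets C14 as S under auxiliary control regardless of the remote C12 centre.

Step 11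
Reactants: 17 (E)-RAMP hydrazone of (2S,4S)-4-methoxy-2-methyl-5-(trityloxy)pentanal
Product: 18 (2S,4S)-4-methoxy-2-methyl-5-(trityloxy)pentanal
Conditions: O3, CH2Cl2, −78 °C; argon purge; used directly
Reagents that add atoms: ozone, [O-][O+]=O
Why: Ozonolytic cleavage of the C=N bond at low temperature frees the α-branched aldehyde without acid or base, so C14 should not epimerise and the trityl ether survives.

Step 12
Reactants: 19 3,5-dibromophenol
Product: 20 (3,5-dibromophenoxy)triisopropylsilane
Conditions: TIPSCl, imidazole, DMF, rt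
Reagents that add atoms: triisopropylsilyl chloride, CC(C)[Si](Cl)(C(C)C)C(C)C
Why: Silyl ether formation masks the phenol with a bulky group that tolerates organolithium reagents, carbonate base and mild acid.

Step 13
Reactants: 20 (3,5-dibromophenoxy)triisopropylsilane; 18 (2S,4S)-4-methoxy-2-methyl-5-(trityloxy)pentanal
Product: 23 (1R,2S,4S)-1-[3-bromo-5-(triisopropylsilyloxy)phenyl]-4-methoxy-2-methyl-5-(trityloxy)pentan-1-ol, via aryllithium 21 (not isolated), via arylbutylzinc 22 (not isolated)
Conditions: 20 (2 equiv), n-BuLi (2 equiv), t-BuOMe, −78 °C; cannulate into n-BuZnCl (from ZnCl2 + n-BuLi), −78 → 0 °C; TEEDA, (−)-MIB (10 mol %), toluene; 18, 0 °C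
Reagents that add atoms: none
Why: Mono bromine–lithium exchange of the symmetric dibromide, transmetalation and amino-alcohol-catalysed asymmetric arylzinc addition deliver the aryl group to the Si face of the aldehyde, the same face that the Felkin–Anh model favours for the 14S aldehyde, so catalyst and substrate reinforce each other in setting C15 as R (14,15-syn).

Step 14
Reactants: 23 (1R,2S,4S)-1-[3-bromo-5-(triisopropylsilyloxy)phenyl]-4-methoxy-2-methyl-5-(trityloxy)pentan-1-ol
Product: 24 C15 TBS ether of 23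
Conditions: TBSOTf, 2,6-lutidine, CH2Cl2, −78 → 0 °C
Reagents that add atoms: tert-butyldimethylsilyl triflate, CC(C)(C)[Si](C)(C)OS(=O)(=O)C(F)(F)F
Why: Silylation with the triflate and a hindered base protects the congested benzylic alcohol at oxygen, so C15 keeps its configuration and the buffered medium spares the trityl ether.

Step 15
Reactants: 24 C15 TBS ether of 23
Product: 25 (2S,4S,5R)-5-[3-bromo-5-(triisopropylsilyloxy)phenyl]-5-(tert-butyldimethylsilyloxy)-2-methoxy-4-methylpentan-1-ol
Conditions: p-TsOH·H2O (10 mol %), MeOH/CH2Cl2, 0 °C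
Reagents that add atoms: none
Why: SN1 methanolysis of the trityl ether is much faster than acid solvolysis of the hindered secondary TBS ether or of the aryl TIPS ether, so only the C11 oxygen is released.

Step 16
Reactants: 25 (2S,4S,5R)-5-[3-bromo-5-(triisopropylsilyloxy)phenyl]-5-(tert-butyldimethylsilyloxy)-2-methoxy-4-methylpentan-1-ol
Product: 26 (2S,4S,5R)-5-[3-bromo-5-(triisopropylsilyloxy)phenyl]-5-(tert-butyldimethylsilyloxy)-2-methoxy-4-methylpentanal
Conditions: DMP, pyridine, CH2Cl2, 0 °C → rt; used directly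
Reagents that add atoms: none
Why: Dess–Martin oxidation gives the C11 aldehyde under near-neutral conditions that should not epimerise the α-methoxy centre C12 or disturb the silyl ethers.

Step 17
Reactants: 26 (2S,4S,5R)-5-[3-bromo-5-(triisopropylsilyloxy)phenyl]-5-(tert-butyldimethylsilyloxy)-2-methoxy-4-methylpentanal; 12 tributyl(penta-2,3-dien-2-yl)stannane (enantiomer matched to the required 10S,11R configuration)
Product: 27 (1R,2S,4S,5R,6S)-1-[3-bromo-5-(triisopropylsilyloxy)phenyl]-1-(tert-butyldimethylsilyloxy)-4-methoxy-2,6-dimethylnon-7-yn-5-ol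
Conditions: 12 (1.5 equiv), BF3·OEt2, CH2Cl2, −78 °C
Reagents that add atoms: none
Why: The BF3-promoted SE2′ propargylation with a chiral allenylstannane runs through an open antiperiplanar transition state with attack anti to tin, giving the 10,11-syn adduct (C10 S, C11 R), and the pairing is matched because Felkin–Anh attack on the α-methoxy aldehyde under a non-chelating Lewis acid gives the same C11 configuration (11,12-anti).

Step 18
Reactants: 27 (1R,2S,4S,5R,6S)-1-[3-bromo-5-(triisopropylsilyloxy)phenyl]-1-(tert-butyldimethylsilyloxy)-4-methoxy-2,6-dimethylnon-7-yn-5-ol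
Product: 28 C11 TBS ether of 27 (C8–C21 methyl alkyne)
Conditions: TBSOTf, 2,6-lutidine, CH2Cl2, 0 °C → rt
Reagents that add atoms: tert-butyldimethylsilyl triflate, CC(C)(C)[Si](C)(C)OS(=O)(=O)C(F)(F)F
Why: Silylation with the reactive triflate overcomes the hindrance at C11, so that later only the C7 hydroxyl will be free.

Step 19
Reactants: 28 C11 TBS ether of 27 (C8–C21 methyl alkyne); 7 methyl (2E,6S)-6-methoxy-2-methyl-7-oxohept-2-enoate
Product: 31 methyl (2E,6S,7S,8E,10S,11R,12S,14S,15R)-15-[3-bromo-5-(triisopropylsilyloxy)phenyl]-11,15-bis(tert-butyldimethylsilyloxy)-7-hydroxy-6,12-dimethoxy-2,8,10,14-tetramethylpentadeca-2,8-dienoate, via alkenylzirconocene 29 (not isolated), via alkenylmethylzinc 30 (not isolated)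
Conditions: Cp2Zr(H)Cl (1.5 equiv), toluene, 50 °C; Me2Zn, −65 °C; 7 (1.5 equiv), −65 → 0 °C
Reagents that add atoms: none
Why: Syn hydrozirconation places zirconium on C8 away from the branched C10, zirconium-to-zinc transmetalation keeps the E geometry, and the alkenylzinc adds to the zinc-chelated α-methoxy aldehyde (Cram chelate model) opposite the C5 chain to set C7 as S (6,7-syn), while the ester and the aryl bromide are inert to both metals.

Step 20
Reactants: 31 methyl ester of the seco chain
Product: 32 (2E,6S,7S,8E,10S,11R,12S,14S,15R)-15-[3-bromo-5-(triisopropylsilyloxy)phenyl]-11,15-bis(tert-butyldimethylsilyloxy)-7-hydroxy-6,12-dimethoxy-2,8,10,14-tetramethylpentadeca-2,8-dienamide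
Conditions: Me3Al, NH4Cl, toluene, 0 °C → rt; then 31, 50 °C
Reagents that add atoms: ammonium chloride, [NH4+].[Cl-]
Why: Weinreb-type aminolysis with an aluminium amide converts the methyl ester directly into the primary amide without aqueous base, so the aryl silyl ether, the TBS ethers and the aryl bromide survive and the C7 hydroxyl is only masked transiently as its aluminium alkoxide.

Step 21
Reactants: 32 seco primary enamide aryl bromide
Product: 33 macrolactam with free C7 hydroxyl (11,15-bis-O-TBS, 18-O-TIPS)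
Conditions: CuI (50 mol %), DMEDA (1 equiv), K2CO3 (3 equiv), toluene (2 mM), 110 °C, argon
Reagents that add atoms: none
Why: K2CO3 deprotonates the copper-bound primary amide to a diamine-ligated monovalent copper amidate, which activates the C20–Br bond (oxidative addition to trivalent copper) and releases the anilide by C–N reductive elimination, regenerating the catalyst. The closest known reaction is the Goldberg amidation of aryl bromides with primary amides under CuI/1,2-diamine catalysis, which is also known in intramolecular form for macrolactams. The single ring formed is the 19-membered ansa lactam (N, C1–C16, C21, C20), closed end-to-end by N-arylation with the arene bridged meta. No stereocentre is created, and none should epimerise under the weak, insoluble carbonate base. Selectivity for nitrogen is secured because the C1 carboxamide is the only N–H group (the carbamate comes later), K2CO3 does not generate the C7 alkoxide, diamine-ligated copper does not arylate aliphatic alcohols, and the phenol stays masked as its TIPS ether. Millimolar dilution favours ring closure over oligomerisation, and no regiochemical question arises because a single C–Br bond is left on the ring.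

Step 22
Reactants: 33 macrolactam with free C7 hydroxyl
Product: 35 C7 carbamate of 33, via trichloroacetyl carbamate 34 (not isolated)
Conditions: Cl3CC(O)NCO, CH2Cl2, 0 °C; then neutral Al2O3, rt
Reagents that add atoms: trichloroacetyl isocyanate, O=C=NC(=O)C(Cl)(Cl)Cl
Why: Carbamoylation by addition of the only free hydroxyl group to the highly electrophilic acyl isocyanate, followed by hydrolysis of the activated trichloroacetyl imide on neutral alumina, leaves the C7–O bond intact (configuration retained) and spares the aryl silyl ether and the much less nucleophilic anilide.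

Step 23
Reactants: 35 C7 carbamate of 33
Product: 36 target CNP0309815.1
Conditions: HF·pyridine, pyridine/THF, 0 °C → rt
Reagents that add atoms: none
Why: Fluoride-driven global desilylation cleaves all three Si–O bonds under buffered conditions that should spare the allylic carbamate, the benzylic alcohol (not stabilised towards ionisation by its meta substituents) and the lactam.

**Compound list**

1 | (S)-glycidyl trityl ether | C1O[C@@H]1COC(c1ccccc1)(c1ccccc1)c1ccccc1 | starting material
2 | (2S)-1-(trityloxy)hex-5-en-2-ol | C=CCC[C@H](O)COC(c1ccccc1)(c1ccccc1)c1ccccc1 | intermediate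
3 | (5S)-5-methoxy-6-(trityloxy)hex-1-ene | C=CCC[C@H](OC)COC(c1ccccc1)(c1ccccc1)c1ccccc1 | intermediate
4 | methyl methacrylate | C=C(C)C(=O)OC | starting material
5 | methyl (2E,6S)-6-methoxy-2-methyl-7-(trityloxy)hept-2-enoate | COC(=O)/C(C)=C/CC[C@H](OC)COC(c1ccccc1)(c1ccccc1)c1ccccc1 | intermediate
6 | methyl (2E,6S)-7-hydroxy-6-methoxy-2-methylhept-2-enoate | COC(=O)/C(C)=C/CC[C@H](OC)CO | intermediate
7 | methyl (2E,6S)-6-methoxy-2-methyl-7-oxohept-2-enoate | COC(=O)/C(C)=C/CC[C@H](OC)C=O | intermediate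
8 | but-3-yn-2-ol (one enantiomer; configuration of 8–12 left unspecified in the SMILES) | C#CC(C)O | starting material
9 | dilithiated but-3-yn-2-ol | [Li]C#CC(C)O[Li] | intermediate
10 | pent-3-yn-2-ol | CC#CC(C)O | intermediate
11 | pent-3-yn-2-yl methanesulfonate | CC#CC(C)OS(C)(=O)=O | intermediate
12 | tributyl(penta-2,3-dien-2-yl)stannane | CC([Sn](CCCC)(CCCC)CCCC)=C=C([H])C | intermediate
13 | RAMP, (R)-1-amino-2-(methoxymethyl)pyrrolidine | COC[C@H]1CCCN1N | starting material
14 | (4S)-4-methoxy-5-(trityloxy)pentanal | O=CCC[C@H](OC)COC(c1ccccc1)(c1ccccc1)c1ccccc1 | intermediate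
15 | (E)-RAMP hydrazone of 14 | COC[C@H]1CCCN1/N=C/CC[C@H](OC)COC(c1ccccc1)(c1ccccc1)c1ccccc1 | intermediate
16 | lithium azaenolate of 15 | [Li+].COC[C@H]1CCCN1[N-]/C=C/C[C@H](OC)COC(c1ccccc1)(c1ccccc1)c1ccccc1 | intermediate
17 | (E)-RAMP hydrazone of (2S,4S)-4-methoxy-2-methyl-5-(trityloxy)pentanal | COC[C@H]1CCCN1/N=C/[C@@H](C)C[C@H](OC)COC(c1ccccc1)(c1ccccc1)c1ccccc1 | intermediate
18 | (2S,4S)-4-methoxy-2-methyl-5-(trityloxy)pentanal | O=C[C@@H](C)C[C@H](OC)COC(c1ccccc1)(c1ccccc1)c1ccccc1 | intermediate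
19 | 3,5-dibromophenol | Oc1cc(Br)cc(Br)c1 | starting material
20 | (3,5-dibromophenoxy)triisopropylsilane | CC(C)[Si](Oc1cc(Br)cc(Br)c1)(C(C)C)C(C)C | intermediate
21 | [3-bromo-5-(triisopropylsilyloxy)phenyl]lithium | [Li]c1cc(Br)cc(O[Si](C(C)C)(C(C)C)C(C)C)c1 | intermediate
22 | butyl[3-bromo-5-(triisopropylsilyloxy)phenyl]zinc | CCCC[Zn]c1cc(Br)cc(O[Si](C(C)C)(C(C)C)C(C)C)c1 | intermediate
23 | (1R,2S,4S)-1-[3-bromo-5-(triisopropylsilyloxy)phenyl]-4-methoxy-2-methyl-5-(trityloxy)pentan-1-ol | C(c1ccccc1)(c1ccccc1)(c1ccccc1)OC[C@@H](OC)C[C@H](C)[C@@H](O)c1cc(Br)cc(O[Si](C(C)C)(C(C)C)C(C)C)c1 | intermediate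
24 | C15 TBS ether of 23 | C(c1ccccc1)(c1ccccc1)(c1ccccc1)OC[C@@H](OC)C[C@H](C)[C@@H](O[Si](C)(C)C(C)(C)C)c1cc(Br)cc(O[Si](C(C)C)(C(C)C)C(C)C)c1 | intermediate
25 | (2S,4S,5R)-5-aryl-5-(TBSO)-2-methoxy-4-methylpentan-1-ol (aryl = 3-bromo-5-TIPSO-phenyl) | OC[C@@H](OC)C[C@H](C)[C@@H](O[Si](C)(C)C(C)(C)C)c1cc(Br)cc(O[Si](C(C)C)(C(C)C)C(C)C)c1 | intermediate
26 | (2S,4S,5R)-5-aryl-5-(TBSO)-2-methoxy-4-methylpentanal (C11 aldehyde) | O=C[C@@H](OC)C[C@H](C)[C@@H](O[Si](C)(C)C(C)(C)C)c1cc(Br)cc(O[Si](C(C)C)(C(C)C)C(C)C)c1 | intermediate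
27 | (10S,11R,12S,14S,15R) homopropargylic alcohol, C8–C21 | CC#C[C@H](C)[C@@H](O)[C@@H](OC)C[C@H](C)[C@@H](O[Si](C)(C)C(C)(C)C)c1cc(Br)cc(O[Si](C(C)C)(C(C)C)C(C)C)c1 | intermediate
28 | C11 TBS ether of 27 | CC#C[C@H](C)[C@@H](O[Si](C)(C)C(C)(C)C)[C@@H](OC)C[C@H](C)[C@@H](O[Si](C)(C)C(C)(C)C)c1cc(Br)cc(O[Si](C(C)C)(C(C)C)C(C)C)c1 | intermediate
29 | (E)-C8 alkenylzirconocene chloride | Cl[Zr](C1C=CC=C1)(C1C=CC=C1)/C(C)=C/[C@H](C)[C@@H](O[Si](C)(C)C(C)(C)C)[C@@H](OC)C[C@H](C)[C@@H](O[Si](C)(C)C(C)(C)C)c1cc(Br)cc(O[Si](C(C)C)(C(C)C)C(C)C)c1 | intermediate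
30 | (E)-C8 alkenyl(methyl)zinc | C[Zn]/C(C)=C/[C@H](C)[C@@H](O[Si](C)(C)C(C)(C)C)[C@@H](OC)C[C@H](C)[C@@H](O[Si](C)(C)C(C)(C)C)c1cc(Br)cc(O[Si](C(C)C)(C(C)C)C(C)C)c1 | intermediate
31 | seco methyl ester (2E,8E,6S,7S,10S,11R,12S,14S,15R) | COC(=O)/C(C)=C/CC[C@H](OC)[C@@H](O)/C(C)=C/[C@H](C)[C@@H](O[Si](C)(C)C(C)(C)C)[C@@H](OC)C[C@H](C)[C@@H](O[Si](C)(C)C(C)(C)C)c1cc(O[Si](C(C)C)(C(C)C)C(C)C)cc(Br)c1 | intermediate
32 | seco primary enamide aryl bromide | NC(=O)/C(C)=C/CC[C@H](OC)[C@@H](O)/C(C)=C/[C@H](C)[C@@H](O[Si](C)(C)C(C)(C)C)[C@@H](OC)C[C@H](C)[C@@H](O[Si](C)(C)C(C)(C)C)c1cc(O[Si](C(C)C)(C(C)C)C(C)C)cc(Br)c1 | intermediate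
33 | macrolactam, C7-OH free, 11,15-bis-O-TBS, 18-O-TIPS | CO[C@H]1C[C@H](C)[C@@H](O[Si](C)(C)C(C)(C)C)c2cc(O[Si](C(C)C)(C(C)C)C(C)C)cc(c2)NC(=O)/C(C)=C/CC[C@H](OC)[C@@H](O)/C(C)=C/[C@H](C)[C@H]1O[Si](C)(C)C(C)(C)C | intermediate
34 | C7 N-(trichloroacetyl)carbamate of 33 | CO[C@H]1C[C@H](C)[C@@H](O[Si](C)(C)C(C)(C)C)c2cc(O[Si](C(C)C)(C(C)C)C(C)C)cc(c2)NC(=O)/C(C)=C/CC[C@H](OC)[C@@H](OC(=O)NC(=O)C(Cl)(Cl)Cl)/C(C)=C/[C@H](C)[C@H]1O[Si](C)(C)C(C)(C)C | intermediate
35 | C7 carbamate of 33 | CO[C@H]1C[C@H](C)[C@@H](O[Si](C)(C)C(C)(C)C)c2cc(O[Si](C(C)C)(C(C)C)C(C)C)cc(c2)NC(=O)/C(C)=C/CC[C@H](OC)[C@@H](OC(N)=O)/C(C)=C/[C@H](C)[C@H]1O[Si](C)(C)C(C)(C)C | intermediate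
36 | CNP0309815.1 | CO[C@H]1C[C@H](C)[C@@H](O)c2cc(O)cc(c2)NC(=O)/C(C)=C/CC[C@H](OC)[C@@H](OC(N)=O)/C(C)=C/[C@H](C)[C@H]1O | target

Total step count: 23. Longest linear sequence: 16 (steps 1, 2, 9–11, 13–23).

**Steps most likely to fail**

**Step 21.** The flexible chain may couple intermolecularly and oligomerise, the aryl bromide may be lost by reduction, or the copper cycle may stall.
- The fallback forms the N–C20 bond intermolecularly and closes the ring at N–C1 instead.
- It sets out from ester 31. Buchwald–Hartwig coupling with benzophenone imine (Pd2(dba)3, BINAP, Cs2CO3, toluene, 90 °C) should give the N-aryl benzophenone imine F1.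
- Transimination with NH2OH·HCl/NaOAc in MeOH then gives the aniline methyl ester F2, and Me3SnOH in warm 1,2-dichloroethane gives the seco amino acid F3.
- Macrolactamisation with BOPCl/i-Pr2NEt in hot dilute toluene comes back to the route at 33.

**Step 19.** Zirconium placement on the alkyne may be incompletely controlled, the zirconium-to-zinc exchange may be slow, or chelate control may erode and cause poor facial selectivity at C7.
- The fallback separates bond formation from stereocontrol and sets out from 28.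
- Zirconocene 29 is quenched with I2 to give the (E)-vinyl iodide F4, which can be purified from any regioisomer.
- Nozaki–Hiyama–Kishi coupling with 7 (CrCl2, catalytic NiCl2, DMSO/THF; the aryl bromide is inert to divalent chromium) gives 31 together with the 7-epimeric alcohol F5.
- Dess–Martin oxidation of the mixture gives the C7 enone F6.
- Corey–Bakshi–Shibata reduction with (S)-Me-CBS/BH3·SMe2 comes back at 31. The alkenyl group acts as the large substituent, and the catalyst is matched with the Felkin–Anh preference of the α-methoxy ketone.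

**Step 13.** Aryl transfer from zinc may be sluggish, butyl transfer may compete, or a salt-promoted background addition may lower the facial selectivity at C15.
- The fallback sets C15 by ketone reduction and sets out from 18.
- Aryllithium 21 is added directly (Et2O, −78 °C) to give 23 mixed with the 15-epimeric alcohol F7.
- Dess–Martin oxidation converges both alcohols on the aryl ketone F8.
- Corey–Bakshi–Shibata reduction with Me-CBS/BH3·SMe2 (catalyst enantiomer chosen for the 15R alcohol) comes back at 23. The aryl group acts as the large substituent, and the catalyst has to override the modest substrate bias.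

Further compounds
F1 | step 21 | N-aryl benzophenone imine of the seco methyl ester | COC(=O)/C(C)=C/CC[C@H](OC)[C@@H](O)/C(C)=C/[C@H](C)[C@@H](O[Si](C)(C)C(C)(C)C)[C@@H](OC)C[C@H](C)[C@@H](O[Si](C)(C)C(C)(C)C)c1cc(O[Si](C(C)C)(C(C)C)C(C)C)cc(N=C(c2ccccc2)c2ccccc2)c1
F2 | step 21 | aniline methyl ester | COC(=O)/C(C)=C/CC[C@H](OC)[C@@H](O)/C(C)=C/[C@H](C)[C@@H](O[Si](C)(C)C(C)(C)C)[C@@H](OC)C[C@H](C)[C@@H](O[Si](C)(C)C(C)(C)C)c1cc(O[Si](C(C)C)(C(C)C)C(C)C)cc(N)c1
F3 | step 21 | seco amino acid | OC(=O)/C(C)=C/CC[C@H](OC)[C@@H](O)/C(C)=C/[C@H](C)[C@@H](O[Si](C)(C)C(C)(C)C)[C@@H](OC)C[C@H](C)[C@@H](O[Si](C)(C)C(C)(C)C)c1cc(O[Si](C(C)C)(C(C)C)C(C)C)cc(N)c1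
F4 | step 19 | (E)-C8 vinyl iodide | I/C(C)=C/[C@H](C)[C@@H](O[Si](C)(C)C(C)(C)C)[C@@H](OC)C[C@H](C)[C@@H](O[Si](C)(C)C(C)(C)C)c1cc(O[Si](C(C)C)(C(C)C)C(C)C)cc(Br)c1
F5 | step 19 | 7-epimeric (7R) alcohol of 31 | COC(=O)/C(C)=C/CC[C@H](OC)[C@H](O)/C(C)=C/[C@H](C)[C@@H](O[Si](C)(C)C(C)(C)C)[C@@H](OC)C[C@H](C)[C@@H](O[Si](C)(C)C(C)(C)C)c1cc(O[Si](C(C)C)(C(C)C)C(C)C)cc(Br)c1
F6 | step 19 | C7 enone | COC(=O)/C(C)=C/CC[C@H](OC)C(=O)/C(C)=C/[C@H](C)[C@@H](O[Si](C)(C)C(C)(C)C)[C@@H](OC)C[C@H](C)[C@@H](O[Si](C)(C)C(C)(C)C)c1cc(O[Si](C(C)C)(C(C)C)C(C)C)cc(Br)c1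
F7 | step 13 | 15-epimeric (15S) alcohol of 23 | C(c1ccccc1)(c1ccccc1)(c1ccccc1)OC[C@@H](OC)C[C@H](C)[C@H](O)c1cc(Br)cc(O[Si](C(C)C)(C(C)C)C(C)C)c1
F8 | step 13 | C15 aryl ketone | C(c1ccccc1)(c1ccccc1)(c1ccccc1)OC[C@@H](OC)C[C@H](C)C(=O)c1cc(Br)cc(O[Si](C(C)C)(C(C)C)C(C)C)c1
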